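**Strategy.** The route rests on cutting C6–C7. The homoallylic alcohol array O6–C6–C7–C11=C13 on the ten-membered carbocycle (C6 and C7 are also the fusion atoms of the γ-lactone ring) is the retron of a [2,3]-Wittig rearrangement. In one operation the key step contracts a 13-membered bis-allylic ether (O6 bound to C13) to the cyclodeca-1(10),4-diene, forms C6–C7 and sets C6 and C7. Its precursor is the macrocyclic ether carrying the L-tartrate-derived 8,9-acetonide, a C1=C10 olefin with C2 cis to C9 and trityl-protected C14, the E C4=C5 olefin, and a C7=C11 olefin with C13 trans to C8 whose C12 hydroxymethyl arm is free.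

Key step: step 18

Remark on numbering: germacranolide numbering of the target is used throughout (C12 lactone carbonyl, C13 exocyclic methylene, C14 formyl carbon, C15 methyl on C4). The contracted ether therefore links O6 to C13, and the arm on C11 that bears the free hydroxyl is C12. The C7=C11 geometry is given as a ring relationship (C13 trans to C8) because its E/Z label changes with the protecting group.

Remark on the precursor: compared with a design carrying a p-methoxybenzyl ether on O12 and a silyl ether on O14, O12 is left free (lithium alkoxide in the flask) and O14 carries a trityl group. This removes a benzyl allyl ether that could itself rearrange and is meant to steer lithiation to C6.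

**Route**

Step 1
Reactants: 1 geranyl acetate
Product: 3 (E)-6-hydroxy-3-methylhex-2-en-1-yl acetate, via aldehyde 2 (not isolated)
Conditions: O3, CH2Cl2/MeOH, −78 °C; Me2S; then NaBH4, 0 °C
Reagents that add atoms: ozone, [O-][O+]=O
Why: Ozonolysis should cleave the remote, electron-rich trisubstituted olefin faster than the one deactivated by the allylic acetate, and borohydride reduction of the aldehyde gives the C1 alcohol with the E C4=C5 olefin untouched.

Step 2
Reactants: 3 (E)-6-hydroxy-3-methylhex-2-en-1-yl acetate
Product: 4 (E)-6-iodo-3-methylhex-2-en-1-yl acetate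
Conditions: I2, PPh3, imidazole, CH2Cl2, 0 °C
Reagents that add atoms: iodine, II
Why: Appel-type iodination (Garegg–Samuelsson conditions) of a primary alcohol, neutral enough to leave the allylic acetate alone.

Step 3
Reactants: 4 (E)-6-iodo-3-methylhex-2-en-1-yl acetate
Product: 5 [(E)-6-acetoxy-4-methylhex-4-en-1-yl]triphenylphosphonium iodide
Conditions: PPh3, MeCN, reflux
Reagents that add atoms: triphenylphosphine, c1ccc(cc1)P(c1ccccc1)c1ccccc1
Why: SN2 quaternisation of the phosphine by the primary iodide gives the Wittig salt that carries C1–C6.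

Step 4
Reactants: 6 dimethyl (4R,5R)-2,2-dimethyl-1,3-dioxolane-4,5-dicarboxylate
Product: 7 methyl (4R,5S)-5-(hydroxymethyl)-2,2-dimethyl-1,3-dioxolane-4-carboxylate
Conditions: NaBH4 (0.6 equiv), MeOH, 0 °C
Reagents that add atoms: none
Why: Borohydride reduction of an activated α-alkoxy ester with a limited hydride charge should give mainly the mono-alcohol (the two esters are homotopic, so only one mono-alcohol exists; diol and diester are separable) and leaves C8 and C9 untouched.

Step 5
Reactants: 7 methyl (4R,5S)-5-(hydroxymethyl)-2,2-dimethyl-1,3-dioxolane-4-carboxylate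
Product: 8 methyl (4R,5R)-5-formyl-2,2-dimethyl-1,3-dioxolane-4-carboxylate
Conditions: Dess–Martin periodinane, NaHCO3, CH2Cl2, 0 °C to rt
Reagents that add atoms: none
Why: Buffered Dess–Martin oxidation gives the α-alkoxy aldehyde, and the trans-dioxolane is the thermodynamically preferred arrangement so C9 is not endangered.

Step 6
Reactants: 8 methyl (4R,5R)-5-formyl-2,2-dimethyl-1,3-dioxolane-4-carboxylate
Product: 9 methyl (4R,5S)-2,2-dimethyl-5-vinyl-1,3-dioxolane-4-carboxylate
Conditions: Ph3PCH3Br, KN(SiMe3)2, THF, −78 to 0 °C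
Reagents that add atoms: methyltriphenylphosphonium bromide, C[P+](c1ccccc1)(c1ccccc1)c1ccccc1.[Br-]
Why: Wittig methylenation of the aldehyde is much faster than attack of the ylide on the methyl ester at low temperature, and it introduces C14.

Step 7
Reactants: 9 methyl (4R,5S)-2,2-dimethyl-5-vinyl-1,3-dioxolane-4-carboxylate
Product: 10 methyl (4R,5S)-5-(1,2-dihydroxyethyl)-2,2-dimethyl-1,3-dioxolane-4-carboxylate (both carbinol epimers)
Conditions: OsO4 (cat.), N-methylmorpholine N-oxide, acetone/H2O, rt; used at once
Reagents that add atoms: N-methylmorpholine N-oxide, C[N+]1([O-])CCOCC1; water, O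
Why: Upjohn dihydroxylation of the terminal olefin; the new carbinol centre (C10) becomes a ketone in step 9, so its configuration does not matter.

Step 8
Reactants: 10 methyl (4R,5S)-5-(1,2-dihydroxyethyl)-2,2-dimethyl-1,3-dioxolane-4-carboxylate
Product: 11 methyl (4R,5S)-5-[1-hydroxy-2-(trityloxy)ethyl]-2,2-dimethyl-1,3-dioxolane-4-carboxylate
Conditions: TrCl, Et3N, DMAP (cat.), CH2Cl2, rt
Reagents that add atoms: trityl chloride, ClC(c1ccccc1)(c1ccccc1)c1ccccc1
Why: Tritylation is confined to the primary C14 hydroxyl for steric reasons, and it also prevents lactonisation onto the ester.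

Step 9
Reactants: 11 methyl (4R,5S)-5-[1-hydroxy-2-(trityloxy)ethyl]-2,2-dimethyl-1,3-dioxolane-4-carboxylate
Product: 12 methyl (4R,5R)-2,2-dimethyl-5-[(trityloxy)acetyl]-1,3-dioxolane-4-carboxylate
Conditions: Dess–Martin periodinane, NaHCO3, CH2Cl2, rt
Reagents that add atoms: none
Why: Dess–Martin oxidation of the remaining secondary alcohol gives the C10 ketone flanked by the dioxolane (C9) and the trityloxymethyl group (C14).

Step 10
Reactants: 5 [(E)-6-acetoxy-4-methylhex-4-en-1-yl]triphenylphosphonium iodide; 12 methyl (4R,5R)-2,2-dimethyl-5-[(trityloxy)acetyl]-1,3-dioxolane-4-carboxylate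
Product: 14 methyl (4R,5S)-5-[(2Z,6E)-8-acetoxy-6-methyl-1-(trityloxy)octa-2,6-dien-2-yl]-2,2-dimethyl-1,3-dioxolane-4-carboxylate, via phosphorus ylide 13 (not isolated)
Conditions: KN(SiMe3)2 (1.0 equiv), THF, −78 °C; then 12, −78 to 0 °C
Reagents that add atoms: none
Why: Wittig olefination of an α-oxygenated ketone with a salt-free non-stabilised ylide (the Z-selective variant known for α-alkoxy ketones) should place the ylide chain cis to the larger, α-branched dioxolanyl group, that is C2 cis to C9 and trans to C14, and the ketone should react far faster than either ester.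

Step 11
Reactants: 14 methyl (4R,5S)-5-[(2Z,6E)-8-acetoxy-6-methyl-1-(trityloxy)octa-2,6-dien-2-yl]-2,2-dimethyl-1,3-dioxolane-4-carboxylate
Product: 15 (4R,5S)-5-[(2Z,6E)-8-hydroxy-6-methyl-1-(trityloxy)octa-2,6-dien-2-yl]-2,2-dimethyl-1,3-dioxolane-4-carbaldehyde
Conditions: i-Bu2AlH (3.5 equiv), CH2Cl2, −78 °C; MeOH, then KNaC4H4O6 (aq)
Reagents that add atoms: none
Why: At −78 °C the α-alkoxy methyl ester should stop at the chelated tetrahedral aluminate and give the C7 aldehyde on work-up, while the same reagent cleaves the C6 acetate reductively.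

Step 12
Reactants: 16 ethyl (triphenylphosphoranylidene)acetate; 17 (chloromethoxy)triisopropylsilane
Product: 19 ethyl 3-(triisopropylsilyloxy)-2-(triphenylphosphoranylidene)propanoate, via phosphonium chloride 18 (not isolated)
Conditions: 16 (2.1 equiv), toluene, 60 °C; filtration
Reagents that add atoms: none
Why: C-alkylation of the stabilised ylide by the reactive chloromethyl ether followed by transylidation (a second equivalent of 16 deprotonates the new phosphonium salt) is the standard entry to α-substituted ester ylides.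

Step 13
Reactants: 15 (4R,5S)-5-[(2Z,6E)-8-hydroxy-6-methyl-1-(trityloxy)octa-2,6-dien-2-yl]-2,2-dimethyl-1,3-dioxolane-4-carbaldehyde; 19 ethyl 3-(triisopropylsilyloxy)-2-(triphenylphosphoranylidene)propanoate
Product: 20 seco enoate (ethyl ester C13 trans to C8; C12H2OTIPS cis to C8; free C6 hydroxyl)
Conditions: toluene, 70 °C
Reagents that add atoms: none
Why: Wittig reaction of an α-branched ester-stabilised ylide with an α-alkoxy aldehyde in an aprotic solvent is reliably E-selective, which puts the ester carbon (C13) trans and the silyloxymethyl arm (C12) cis to C8.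

Step 14
Reactants: 20 seco enoate
Product: 21 chloro enoate (C6 chloride)
Conditions: N-chlorosuccinimide, Me2S, CH2Cl2, −20 to 0 °C
Reagents that add atoms: N-chlorosuccinimide, O=C1CCC(=O)N1Cl
Why: Corey–Kim chlorination converts the primary allylic alcohol into the chloride under neutral conditions without allylic transposition or loss of the E geometry.

Step 15
Reactants: 21 chloro enoate
Product: 22 chloro alcohol (C13 hydroxyl; C6 chloride)
Conditions: i-Bu2AlH (2.5 equiv), CH2Cl2, −78 °C
Reagents that add atoms: none
Why: 1,2-Reduction of the enoate by the aluminium hydride gives the allylic alcohol, while the allylic chloride and the silyl and trityl ethers are inert at −78 °C.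

Step 16
Reactants: 22 chloro alcohol
Product: 23 13-membered bis-allylic ether (O12 TIPS ether)
Conditions: NaH, Bu4NI (cat.), THF, high dilution (slow addition), 0 to 45 °C
Reagents that add atoms: none
Why: Intramolecular Williamson etherification of a primary allylic alkoxide with a primary allylic halide (13-exo-tet) under high dilution is the established way to close such macrocyclic diallyl ethers.

Step 17
Reactants: 23 13-membered bis-allylic ether (O12 TIPS ether)
Product: 24 13-membered bis-allylic ether with free C12 hydroxymethyl group (precursor of the key step)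
Conditions: Bu4NF, THF, 0 °C to rt
Reagents that add atoms: none
Why: Fluoride cleaves the primary silyl ether while the trityl ether, acetonide and allylic ether are untouched.

Step 18
Reactants: 24 13-membered bis-allylic ether with free C12 hydroxymethyl group
Product: 26 ten-membered diol (C6 hydroxyl; C7 3-hydroxyprop-1-en-2-yl group), via C6-lithio alkoxide 25 (not isolated)
Conditions: n-BuLi (3 equiv), THF, −78 to −20 °C; then H2O
Reagents that add atoms: none
Why: The first equivalent of base forms the C12 lithium alkoxide, further base removes a C6 proton (allylic and α to the ether oxygen), and the carbanion undergoes a suprafacial [2,3]-sigmatropic shift through a five-membered envelope transition state that makes C6–C7 and breaks O–C13, so that C13 becomes the exocyclic methylene and O6 an alkoxide. The closest known reaction is the [2,3]-Wittig ring contraction of 13-membered bis-allylic ethers to germacrane-type cyclodecadienols. The ten-membered carbocycle is closed transannularly (ring contraction 13 to 10), the carbanion adding to the C7 terminus of the allyl unit in SN2′ fashion. C6 (R) relative to C7 follows from the ring geometry of C7=C11 (C13 trans to C8) together with the exo position of the C5 vinyl group in the envelope, which gives the trans C6–O/C7–C11 relationship of the later trans lactone. C7 (S) is controlled by C8: the lithium alkoxide on C12 (cis to C8) should bridge to O8 and hold the C8–O bond in the olefin plane, so that C9 and the C1–C5 tether lie on one face and the tethered C6 carbanion reaches only that face. The step needs lithiation at C6 and not at C13 or C14, which the adjacent C12 alkoxide (it disfavours a second negative charge on the C13–C11–C7 allyl unit) and the bulky, non-coordinating trityl ether at C14 are meant to secure.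

Step 19
Reactants: 26 ten-membered diol
Product: 29 α-methylene γ-lactone (8,9-acetonide; C14 trityl ether), via hydroxy enal 27 (not isolated), via lactol 28 (not isolated)
Conditions: TEMPO (cat.), PhI(OAc)2 (2.5 equiv), CH2Cl2, rt
Reagents that add atoms: none
Why: The oxoammonium oxidation takes the primary allylic alcohol in preference to the secondary C6 alcohol, the resulting enal is trapped by O6 as the five-membered lactol, and this is oxidised on to the lactone (oxidative lactonisation of a 2-methylene-1,4-diol).

Step 20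
Reactants: 29 α-methylene γ-lactone (8,9-acetonide; C14 trityl ether)
Product: 30 lactone triol (free hydroxyls at C8 and C9 and C14)
Conditions: AcOH/THF/H2O (4:1:1), 35 °C
Reagents that add atoms: none
Why: Mild aqueous acid removes the trityl ether and the isopropylidene acetal together, and conditions are kept mild because cyclodeca-1(10),4-dienes cyclise transannularly in strong acid.

Step 21
Reactants: 30 lactone triol
Product: 31 9,14-O-(di-tert-butylsilylene) lactone with free C8 hydroxyl
Conditions: t-Bu2Si(OTf)2 (1.05 equiv), 2,6-lutidine, CH2Cl2, −40 to 0 °C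
Reagents that add atoms: di-tert-butylsilyl bis(trifluoromethanesulfonate), CC(C)(C)[Si](OS(=O)(=O)C(F)(F)F)(OS(=O)(=O)C(F)(F)F)C(C)(C)C
Why: The silyl bis-triflate reacts first with the primary C14 hydroxyl and then closes onto O9 to give the six-membered silylene of the 1,3-diol, which differentiates O9 from O8 by ring size and not by a small rate difference.

Step 22
Reactants: 31 9,14-O-(di-tert-butylsilylene) lactone with free C8 hydroxyl
Product: 32 C8 methacrylate (9,14-silylene)
Conditions: methacrylic anhydride, Et3N, DMAP, CH2Cl2, rt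
Reagents that add atoms: methacrylic anhydride, C=C(C)C(=O)OC(=O)C(C)=C
Why: DMAP-catalysed acylation (Steglich-type acyl transfer) of the only free hydroxyl installs the C8 ester with retention at C8.

Step 23
Reactants: 32 C8 methacrylate (9,14-silylene)
Product: 33 C8 methacrylate 9,14-diol
Conditions: HF·pyridine, pyridine, THF, 0 °C
Reagents that add atoms: none
Why: Buffered fluoride cleaves the silylene and leaves the methacrylate, the lactone and both Michael acceptors intact.

Step 24
Reactants: 33 C8 methacrylate 9,14-diol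
Product: 34 C8 methacrylate C14 enal with free C9 hydroxyl
Conditions: TEMPO (cat.), PhI(OAc)2 (1.3 equiv), CH2Cl2, rt
Reagents that add atoms: none
Why: The oxoammonium oxidation is selective for the primary allylic alcohol over the secondary C9 alcohol and stops at the enal in the absence of water; the C1=C10 geometry is already the favoured one for an α-substituted enal (C2 trans to the formyl group).

Step 25
Reactants: 34 C8 methacrylate C14 enal with free C9 hydroxyl
Product: 35 target (CNP0403553.1)
Conditions: Ac2O, pyridine, DMAP (cat.), CH2Cl2, 0 °C to rt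
Reagents that add atoms: acetic anhydride, CC(=O)OC(C)=O
Why: DMAP-catalysed acetylation of the last free hydroxyl; β-elimination is not possible because C10 carries no hydrogen.

**Compound list**

1 | geranyl acetate | CC(C)=CCC/C(C)=C/COC(C)=O | starting material
2 | (E)-3-methyl-6-oxohex-2-en-1-yl acetate | O=CCC/C(C)=C/COC(C)=O | intermediate
3 | (E)-6-hydroxy-3-methylhex-2-en-1-yl acetate | OCCC/C(C)=C/COC(C)=O | intermediate
4 | (E)-6-iodo-3-methylhex-2-en-1-yl acetate | ICCC/C(C)=C/COC(C)=O | intermediate
5 | [(E)-6-acetoxy-4-methylhex-4-en-1-yl]triphenylphosphonium iodide | CC(=O)OC/C=C(\C)CCC[P+](c1ccccc1)(c1ccccc1)c1ccccc1.[I-] | intermediate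
6 | dimethyl (4R,5R)-2,2-dimethyl-1,3-dioxolane-4,5-dicarboxylate (dimethyl 2,3-O-isopropylidene-L-tartrate) | COC(=O)[C@@H]1OC(C)(C)O[C@H]1C(=O)OC | starting material
7 | methyl (4R,5S)-5-(hydroxymethyl)-2,2-dimethyl-1,3-dioxolane-4-carboxylate | COC(=O)[C@@H]1OC(C)(C)O[C@H]1CO | intermediate
8 | methyl (4R,5R)-5-formyl-2,2-dimethyl-1,3-dioxolane-4-carboxylate | COC(=O)[C@@H]1OC(C)(C)O[C@H]1C=O | intermediate
9 | methyl (4R,5S)-2,2-dimethyl-5-vinyl-1,3-dioxolane-4-carboxylate | COC(=O)[C@@H]1OC(C)(C)O[C@H]1C=C | intermediate
10 | methyl (4R,5S)-5-(1,2-dihydroxyethyl)-2,2-dimethyl-1,3-dioxolane-4-carboxylate, both carbinol epimers | COC(=O)[C@@H]1OC(C)(C)O[C@H]1C(O)CO | intermediate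
11 | methyl (4R,5S)-5-[1-hydroxy-2-(trityloxy)ethyl]-2,2-dimethyl-1,3-dioxolane-4-carboxylate, both carbinol epimers | COC(=O)[C@@H]1OC(C)(C)O[C@H]1C(O)COC(c2ccccc2)(c2ccccc2)c2ccccc2 | intermediate
12 | methyl (4R,5R)-2,2-dimethyl-5-[(trityloxy)acetyl]-1,3-dioxolane-4-carboxylate | COC(=O)[C@@H]1OC(C)(C)O[C@H]1C(=O)COC(c2ccccc2)(c2ccccc2)c2ccccc2 | intermediate
13 | [(E)-6-acetoxy-4-methylhex-4-en-1-ylidene]triphenylphosphorane | CC(=O)OC/C=C(\C)CCC=P(c1ccccc1)(c1ccccc1)c1ccccc1 | intermediate
14 | methyl (4R,5S)-5-[(2Z,6E)-8-acetoxy-6-methyl-1-(trityloxy)octa-2,6-dien-2-yl]-2,2-dimethyl-1,3-dioxolane-4-carboxylate (C7 ester, C6 acetate, C2 cis to C9) | COC(=O)[C@@H]1OC(C)(C)O[C@H]1/C(COC(c2ccccc2)(c2ccccc2)c2ccccc2)=C\CC/C(C)=C/COC(C)=O | intermediate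
15 | (4R,5S)-5-[(2Z,6E)-8-hydroxy-6-methyl-1-(trityloxy)octa-2,6-dien-2-yl]-2,2-dimethyl-1,3-dioxolane-4-carbaldehyde (C7 aldehyde, C6 hydroxyl) | O=C[C@@H]1OC(C)(C)O[C@H]1/C(COC(c2ccccc2)(c2ccccc2)c2ccccc2)=C\CC/C(C)=C/CO | intermediate
16 | ethyl (triphenylphosphoranylidene)acetate | CCOC(=O)C=P(c1ccccc1)(c1ccccc1)c1ccccc1 | starting material
17 | (chloromethoxy)triisopropylsilane | ClCO[Si](C(C)C)(C(C)C)C(C)C | starting material
18 | [1-ethoxy-1-oxo-3-(triisopropylsilyloxy)propan-2-yl]triphenylphosphonium chloride | CCOC(=O)C(CO[Si](C(C)C)(C(C)C)C(C)C)[P+](c1ccccc1)(c1ccccc1)c1ccccc1.[Cl-] | intermediate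
19 | ethyl 3-(triisopropylsilyloxy)-2-(triphenylphosphoranylidene)propanoate | CCOC(=O)C(CO[Si](C(C)C)(C(C)C)C(C)C)=P(c1ccccc1)(c1ccccc1)c1ccccc1 | intermediate
20 | seco enoate: ethyl (E)-3-{(4S,5S)-5-[(2Z,6E)-8-hydroxy-6-methyl-1-(trityloxy)octa-2,6-dien-2-yl]-2,2-dimethyl-1,3-dioxolan-4-yl}-2-[(triisopropylsilyloxy)methyl]prop-2-enoate | CCOC(=O)/C(CO[Si](C(C)C)(C(C)C)C(C)C)=C/[C@@H]1OC(C)(C)O[C@H]1/C(COC(c2ccccc2)(c2ccccc2)c2ccccc2)=C\CC/C(C)=C/CO | intermediate
21 | chloro enoate: as 20 with C6 chloride in place of the C6 hydroxyl | CCOC(=O)/C(CO[Si](C(C)C)(C(C)C)C(C)C)=C/[C@@H]1OC(C)(C)O[C@H]1/C(COC(c2ccccc2)(c2ccccc2)c2ccccc2)=C\CC/C(C)=C/CCl | intermediate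
22 | chloro alcohol: C13 allylic alcohol (C13 trans to C8), C12H2OTIPS, (8S,9S)-acetonide, C14 trityl ether, C2 cis to C9, 4E, C6 chloride | OC/C(CO[Si](C(C)C)(C(C)C)C(C)C)=C/[C@@H]1OC(C)(C)O[C@H]1/C(COC(c2ccccc2)(c2ccccc2)c2ccccc2)=C\CC/C(C)=C/CCl | intermediate
23 | 13-membered ether: O links C6 and C13, C12H2OTIPS, (8S,9S)-acetonide, C14 trityl ether, C13 trans to C8, C2 cis to C9, 4E | C1/C(C)=C/COC/C(CO[Si](C(C)C)(C(C)C)C(C)C)=C/[C@@H]2OC(C)(C)O[C@H]2/C(COC(c3ccccc3)(c3ccccc3)c3ccccc3)=C\C1 | intermediate
24 | 13-membered ether as 23 with free C12 hydroxymethyl group (key-step precursor) | C1/C(C)=C/COC/C(CO)=C/[C@@H]2OC(C)(C)O[C@H]2/C(COC(c3ccccc3)(c3ccccc3)c3ccccc3)=C\C1 | intermediate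
25 | C6-lithio derivative of the C12 lithium alkoxide of 24 (configuration at C6 not fixed) | [Li]C1/C=C(\C)CC/C=C(/COC(c3ccccc3)(c3ccccc3)c3ccccc3)[C@@H]2OC(C)(C)O[C@H]2/C=C(\CO[Li])CO1 | intermediate
26 | ten-membered diol: (6R,7S,8S,9S), C6 hydroxyl, C7 3-hydroxyprop-1-en-2-yl, 8,9-acetonide, C14 trityl ether, 1(10)-olefin with C2 cis to C9, 4E | O[C@@H]1/C=C(\C)CC/C=C(/COC(c3ccccc3)(c3ccccc3)c3ccccc3)[C@@H]2OC(C)(C)O[C@H]2[C@H]1C(=C)CO | intermediate
27 | hydroxy enal: as 26 with C12 formyl group | O[C@@H]1/C=C(\C)CC/C=C(/COC(c3ccccc3)(c3ccccc3)c3ccccc3)[C@@H]2OC(C)(C)O[C@H]2[C@H]1C(=C)C=O | intermediate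
28 | 6,12-lactol (both C12 epimers) | OC1O[C@@H]2/C=C(\C)CC/C=C(/COC(c4ccccc4)(c4ccccc4)c4ccccc4)[C@@H]3OC(C)(C)O[C@H]3[C@H]2C1=C | intermediate
29 | 6,12-olide with α-methylene group, 8,9-acetonide, C14 trityl ether | O=C1O[C@@H]2/C=C(\C)CC/C=C(/COC(c4ccccc4)(c4ccccc4)c4ccccc4)[C@@H]3OC(C)(C)O[C@H]3[C@H]2C1=C | intermediate
30 | 8,9,14-trihydroxy-6,12-olide | O=C1O[C@@H]2/C=C(\C)CC/C=C(/CO)[C@H](O)[C@@H](O)[C@H]2C1=C | intermediate
31 | 9,14-O-(di-tert-butylsilylene)-8-hydroxy-6,12-olide | O=C1O[C@@H]2/C=C(\C)CC/C=C3/CO[Si](C(C)(C)C)(C(C)(C)C)O[C@@H]3[C@@H](O)[C@H]2C1=C | intermediate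
32 | 8-O-methacryloyl-9,14-O-(di-tert-butylsilylene)-6,12-olide | O=C1O[C@@H]2/C=C(\C)CC/C=C3/CO[Si](C(C)(C)C)(C(C)(C)C)O[C@@H]3[C@@H](OC(=O)C(C)=C)[C@H]2C1=C | intermediate
33 | 8-O-methacryloyl-9,14-dihydroxy-6,12-olide | O=C1O[C@@H]2/C=C(\C)CC/C=C(/CO)[C@H](O)[C@@H](OC(=O)C(C)=C)[C@H]2C1=C | intermediate
34 | 8-O-methacryloyl-9-hydroxy-14-oxo-6,12-olide | O=C1O[C@@H]2/C=C(\C)CC/C=C(/C=O)[C@H](O)[C@@H](OC(=O)C(C)=C)[C@H]2C1=C | intermediate
35 | CNP0403553.1: (6R,7S,8S,9S)-9-acetoxy-8-methacryloyloxy-14-oxogermacra-1(10),4,11(13)-trien-12,6-olide | C=C(C)C(=O)O[C@H]1[C@H]2C(=C)C(=O)O[C@@H]2/C=C(\C)CC/C=C(/C=O)[C@@H]1OC(C)=O | target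

**Count and risks**

Total step count: 25 (steps 1–3 for the C1–C6 salt, step 12 for the ylide reagent, steps 4–11 and 13–25 in the main line). Longest linear sequence: 21 steps (6 to 35).

Steps most likely to fail:

1. Step 18. What may go wrong: lithiation at C13 instead of C6, attack on the other face of C7 (anti to the C8–O bond, which would give the C6/C7-epimeric pair), a competing [1,2]-shift, or β-elimination that opens the acetonide. Fallback: the C6–C7 bond is made with reversed polarity by an intramolecular Nozaki–Hiyama–Kishi allylation, a known way to close germacrane-type rings. It sets out from chloro alcohol 22. Oxidation of the allylic chloride with N-methylmorpholine N-oxide in MeCN gives hydroxy enal F1. CBr4/PPh3 turns the C13 alcohol into allylic bromide F2. CrCl2 (divalent chromium) in THF at high dilution forms the allylchromium species, which adds through C7 to the C6 aldehyde and gives the ten-membered homoallylic alcohol F3 (anti C6/C7 expected from the chair transition state; the C7 face would have to be checked and diastereomers separated). Bu4NF then removes the silyl group and the route is rejoined at 26.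

2. Step 10. What may go wrong: poor control of the C1=C10 geometry (the two oxygenated α-carbons of 12 compete for directing the ylide chain) and enolisation of the ketone by the basic ylide. Fallback: the geometry is set under thermodynamic instead of kinetic control. It sets out from 14 obtained as an isomer mixture. Formic acid in ether removes the trityl group to give allylic alcohol F4, and MnO2 oxidises it to the α-substituted enal F5. The enal is equilibrated (catalytic iodine or catalytic DABCO) to the favoured isomer with C2 trans to the formyl group, which is the geometry needed. NaBH4/CeCl3 returns F4 as a single isomer and tritylation as in step 8 comes back at 14.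

3. Step 16. What may go wrong: intermolecular etherification, SN2′ attack at C4, or loss of HCl to a diene outrunning ring closure. Fallback: the C–O bond is formed through a π-allyl complex instead of an SN2 displacement. Setting out from 22, the zinc alkoxide (Et2Zn) is cyclised with Pd(PPh3)4 (zerovalent palladium) in THF at high dilution; the allylic chloride ionises to the C4–C6 π-allyl unit, which the alkoxide attacks at the primary terminus C6. The E geometry of C4=C5 should survive because syn–anti exchange would need σ-bonding at the fully substituted C4. This arrives directly at 23 and makes no new compound.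

Further compounds
F1 | step 18 | hydroxy enal: as 22 with C6 formyl group in place of the chloromethyl terminus | OC/C(CO[Si](C(C)C)(C(C)C)C(C)C)=C/[C@@H]1OC(C)(C)O[C@H]1/C(COC(c2ccccc2)(c2ccccc2)c2ccccc2)=C\CC/C(C)=C/C=O
F2 | step 18 | allylic bromide: as F1 with C13 bromide in place of the C13 hydroxyl | BrC/C(CO[Si](C(C)C)(C(C)C)C(C)C)=C/[C@@H]1OC(C)(C)O[C@H]1/C(COC(c2ccccc2)(c2ccccc2)c2ccccc2)=C\CC/C(C)=C/C=O
F3 | step 18 | ten-membered homoallylic alcohol: as 26 with C12 triisopropylsilyl ether | O[C@@H]1/C=C(\C)CC/C=C(/COC(c3ccccc3)(c3ccccc3)c3ccccc3)[C@@H]2OC(C)(C)O[C@H]2[C@H]1C(=C)CO[Si](C(C)C)(C(C)C)C(C)C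
F4 | step 10 | allylic alcohol: as 14 with free C14 hydroxyl | COC(=O)[C@@H]1OC(C)(C)O[C@H]1/C(CO)=C\CC/C(C)=C/COC(C)=O
F5 | step 10 | enal: as 14 with C14 formyl group (C2 trans to the formyl group) | COC(=O)[C@@H]1OC(C)(C)O[C@H]1/C(C=O)=C\CC/C(C)=C/COC(C)=O
F0 | step 16 | none | none
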